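The readings are simulated for substances that don't exist, noise included.

South-west, charged with more reagent in the second phase than east, had lost 35.0 % of its starting material at 40.0 min where east had lost 24.0 %, and this comparison is where we start.

common to all: starting material 0.80 M
- east: reagent in the second phase 1.1 equiv; run made earlier
- south-west: reagent in the second phase 1.8 equiv; run made earlier
- flask: reagent in the second phase 0.800 equiv; time 1.0 h; volume of the second phase over the first 2.0

- east (time / min: target / %, starting material / %): 6.00: 2, 97; 12.0: 4, 95; 20.0: 7, 92; 25.0: 12, 83; 30.0: 11, 85; 40.0: 11, 76
- south-west (time / min: target / %, starting material / %): 2.50: 0, 101; 8.00: 5, 96; 12.0: 8, 93; 20.0: 12, 86; 30.0: 16, 75; 40.0: 19, 65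

(standard deviation of a reading: 1.5 percentage points)

* how much target there is at 1.0 h, in percent of the starting material charged
* the change that raises the amount of target at 1.0 h, in percent of the starting material charged most ("none" if none brings more than 2 percentage points) (elm / larch / none)
* amount of target at 1.0 h, in percent of the starting material charged, after larch

- elm: doubling the transfer coefficient of the reagent in the second phase, all else as stated
- larch: doubling the amount of reagent in the second phase, all else as stated

- in the second phase: reagent in the second phase; everything else is in the first
- charges count per volume of the first phase; a concentration in a rate is the amount of a species over the volume of its own phase; every rate counts per litre of the first phase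
- the earlier runs hold the two phases in the same ratio of volumes as the flask asked about

The bench rule says that the loss of starting material goes with equivalents times time. The charges stand in the ratio 1.64 and the losses in the ratio 1.46, so the rule is usable but runs a little high. The rule that target equals loss stops working in south-west, whose last reading shows 19 % target out of its 35.0 % lost, a ratio of 0.543.

We therefore need a scale for target, and its zero is the even-handed case, a selectivity factor of one, where target is attacked as readily as starting material. In a plain chain of two first-order steps with equal constants, with a fraction x of the starting material left, target then stands at −x ln x. South-west's last reading stands at 0.679 of that curve, and this ratio of target read to even-handed target is what we carry, the kept share.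

Scaling south-west's loss to this flask's charge and time gives 23.3 % lost, an even-handed target of 20.4 %, and so our reckoning of 13.9 %. For larch the same steps give 46.7 % lost and 22.8 % target, a figure we hold to be high, since that loss lies beyond south-west's and south-west's reading at 30.0 min puts the kept share at 0.742, above its last one, though these are two scattered readings.

The forecast gives 13 %, names larch with 18 %, and says of elm: “Doubling transfer removes only the lag and spends the limited reagent sooner”.

The flask gives 13.9 % with 76 % of its starting material left, and larch gives 18.9 %, a gain of 5 percentage points against 1.2 points for elm.

    reagent in the reaction phase ⇌ reagent in the second phase, rate k1*([reagent in the reaction phase] - [reagent in the second phase]/K1) per volume of the first phase (partition coefficient = 0.650, kL = 7.30 × 10⁻⁴ s⁻¹)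
    starting material + reagent in the reaction phase → target (k = 5.70 × 10⁻⁴ L mol⁻¹ s⁻¹)
    reagent in the reaction phase + target → over-reacted product (k = 0.00140 L mol⁻¹ s⁻¹)
    reagent in the reaction phase ⇌ dormant form (K = 1.50, k = 3.90 × 10⁻⁴ s⁻¹)
    starting material + target → side product (k = 1.20 × 10⁻⁴ L mol⁻¹ s⁻¹)

The kept share of this flask is 0.676 at 1.00 h, and the same flask read at 25 min, with 90.5 % of its starting material left and 7.63 % target, stands at 0.845. At 1.00 h target is made 1.48 times faster than it is used up, each step taken net, and at 10.0 h the flask holds 7.96 % target.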